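## The problem

The target is an all-ether phlorotannin: seven benzene rings (A to G) joined in a line by six diaryl ether oxygens, with eighteen free phenolic hydroxyls. It has no stereocentre, so nothing has to be controlled or relayed in three dimensions. The whole task is regiochemistry and C–O bond construction. Rings B, D and F are 1,4-dioxygenated rings whose ether oxygen at position 4 sits between two hydroxyl-bearing carbons. Rings C and E are pentaoxygenated, with ether oxygens on the neighbouring carbons 1 and 6. Ring G is a 3,4,5-trihydroxyphenyl cap. Each ether oxygen has one crowded end (A1, B4, C6, D4, E6, F4, each flanked by two oxygenated carbons) and one open end (B1, C1, D1, E1, F1, G1), so every coupling must be planned from the side that tolerates crowding. The free polyphenol, with its pyrogallol triads on rings C, E and G and a phloroglucinol ring A, is prone to air oxidation. The hydroxyls therefore have to stay masked until the last step, in a form that survives copper salts, organolithium reagents, peracid and ethoxide. The repetition helps: B–C and D–E are the same two-ring unit, and F–G is that unit less one oxygen. The most crowded and most electron-rich ether, A1–O–B1, lies on ring A between the hydroxyl carbons A2 and A6. Because ring A is a 2-aryloxyphloroglucinol with all three hydroxyls free, it is the enol form of a 2-aryloxycyclohexane-1,3,5-trione. It can therefore be folded from a three-carbon malonate (A2, A1, A6) and a three-carbon oxoglutarate (A3, A4, A5), with the A1–O bond made beforehand at an sp3 carbon.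

## Retrosynthesis

**Target 23 to triol 22.** The fifteen O–CH3 bonds on rings B to G are cut last. Methyl is preferred to benzyl because the building blocks 1 and 2 are purchasable as methyl ethers and because methyl survives every reagent of the route. The forward step asks BBr3 to cleave fifteen alkyl aryl ethers while leaving six diaryl ethers, which have no sp3 carbon for bromide to attack.

**Triol 22 to diester 20.** The hydrogens at A3 and A5 are traced back to two ethoxycarbonyl groups. These are the price of using oxoglutarate 18, whose methylenes owe their acidity to them. Phloroglucinol carboxylic acids lose CO2 through their keto tautomers on mild heating, so the forward step is a saponification followed by acidification.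

**Diester 20 to malonate 17 and keto diester 18.** Bonds A2–A3 and A5–A6 are cut. The neighbouring cut, at the A1–O–B1 ether, would need either a 2,4,6-trioxygenated phenol as nucleophile or an aryl halide flanked by two oxygens as electrophile. That is the worst coupling in the molecule. The chosen cut removes ring A altogether and leaves two C3 pieces, one of them a commodity chemical. The forward reaction must deliver two C-acylations, the second one ring-closing, in preference to O-acylation.

**Malonate 17 to phenol 15 and bromomalonate 16.** The O–C(sp3) bond that becomes A1–O is cut. This is a simple phenoxide alkylation at the open position B1, and 15 is a hexamer with a single free hydroxyl.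

**Phenol 15 to bromide 14.** The B1 hydroxyl is traced to bromine. Bromine is inert in the copper-mediated boronic acid couplings, and that inertness is what allows one two-ring unit to be used three times. An oxygen substituent at B1 carried from the start would make ring B as electron-rich as ring C and would spoil the site selectivity of the formylation described below.

**Bromide 14 to phenol 6 and boronic acid 13; 13 to bromide 10; 10 to phenol 6 and boronic acid 9.** The ethers C6–O–D1 and E6–O–F1 are cut between the oxygen and the open carbons D1 and F1. Cutting at B4–O–C1 or D4–O–E1 instead would break the repeating unit and require three different fragments. With the chosen cuts the crowded partner is always the phenol 6 and the boron partner always has free ortho positions, which is the sense in which copper-mediated O-arylation tolerates hindrance. Each cut halves the problem. The boronic acids 13 and 9 come from bromides 10 and 3 by bromine–lithium exchange.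

**Phenol 6 to aldehyde 4 to bromide 3.** The hydroxyl that becomes C6–O or E6–O is traced to a formyl group (Baeyer–Villiger) and the formyl group to a C–H bond (Vilsmeier–Haack). The pentaoxygenated rings are thus reached from a tetraoxygenated ring without a pentaoxygenated starting material. The forward formylation must choose the trimethoxyphenoxy ring over the bromo ring, which it should because that ring has three activating oxygens and no halogen.

**Bromide 3 to phenol 1 and boronic acid 2.** The ether that becomes F4–O–G1 (and, in the reused unit, B4–O–C1 and D4–O–E1) is cut on the open side. Both partners are purchasable, and the bromine that serves every later step is already in place in 1.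

## Roads not taken

**Alternative 1:** Ring B is cut at B1–B2 and B1–B6. The pieces are 3,5-dimethoxy-4H-pyran-4-one A2 and the (2,4,6-trimethoxyphenoxy)methylphosphonium salt A3. In the forward step the ylide of A3 adds to C2 of silyl-activated A2, the 2H-pyran opens, and an intramolecular Wittig reaction closes ring B to give the rings A–B dimer A1 with the B4 oxygen as a silyl ether.
- Merits: like the chosen plan, it makes the A1–O–B1 ether at an sp3 carbon. It also delivers the B4 oxygen already differentiated. Its risky step comes at the very start on small molecules, where failure is cheap. In that respect it is better than the chosen plan, which tests its key step on a late hexamer.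
- Weak points: the ring transformation is itself undemonstrated for a dialkoxy-silyloxypyrylium with an alkoxy-substituted ylide. A2 is not a commodity. After A1, the five rings C to G still have to be joined through B4–O–C1, where a doubly flanked phenol meets a C1 partner that carries an ortho substituent. That is harder than any coupling in the chosen route.
- Comparison: the chosen plan offsets its late risk with commodity C3 partners for ring A, a ring A that needs no oxygen differentiation, and ether couplings that are all of one favourable kind.

**Alternative 2:** Ring C is cut at C2–C3. The precursor is the 4-(1-aryloxyvinyl)-4-silyloxy-2,3-dimethoxycyclobutenone A5, built from dimethyl squarate A6 by addition of a 1-aryloxyvinyl anion. Thermolysis opens A5 to a dienylketene, and 6π electrocyclisation gives the rings A–C trimer A4 with C3 hydroxyl free and C6 oxygen silylated.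
- Merits: the ring expansion of 4-alkenyl-4-hydroxycyclobutenones is a well-established reaction type with fixed regiochemistry. In this respect its key step is more secure than the Claisen folding chosen here. It also places all five oxygens of ring C at once and differentiates C6.
- Weak points: it solves one pentaoxygenated ring of two, so ring E needs a second pass on a larger fragment. The vinyl anion must be generated beside aryl positions that lie between two oxygens and are themselves easily metalated. The route is linear.
- Comparison: the chosen plan reaches both pentaoxygenated rings through one formylation and one Baeyer–Villiger step on a single dimer, and ends with a lower step count.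

**Alternative 3:** Ring D is cut at D5–D6, D1–D2 and D4–D5. The partners are the ethynyl ether A8 of the rings A–C phenol and the 4-aryloxy-3-ethoxycyclobutenone A9 that carries rings E–G. Heating joins them by vinylketene cycloaddition, ring opening and 6π electrocyclisation to the heptamer A7.
- Merits: it is the most convergent of the four plans and could give a shorter longest linear sequence. It makes both crowded ethers on ring D before the ring exists. Benzannulation of cyclobutenones with alkynyl ethers is a known, regiospecific reaction type.
- Weak points: it needs two different three-ring fragments, each with its own pentaoxygenated ring and its own ether couplings. These include the A1–O–B1 coupling on a 2,4,6-trioxygenated ring that the chosen plan avoids. A9 is a sensitive cyclobutenone that has to be built on a large aryloxyacetyl fragment, and A8 is a thermally delicate ynol ether of a crowded phenol.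
- Comparison: the chosen plan cannot match the convergence. It offsets this with one dimer used three times, purchasable reagents throughout and far fewer distinct intermediates.

Key step: step 10

Assumption: methyl ethers are the only phenol protection and all fall in the last step; compounds 1, 2, 16 and 18 are taken as purchasable.

## Route

Step 1
Reactants: 1 4-bromo-2,6-dimethoxyphenol; 2 (3,4,5-trimethoxyphenyl)boronic acid
Product: 3 5-(4-bromo-2,6-dimethoxyphenoxy)-1,2,3-trimethoxybenzene
Conditions: Cu(OAc)2 (2 equiv), pyridine, 4 Å MS, CH2Cl2, air, rt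
Reagents that add atoms: none
Why: Chan–Lam–Evans O-arylation; divalent copper acetate couples phenols that carry two ortho substituents with arylboronic acids that carry none. The aryl bromide is inert, and the bromine blocks the para position against oxidative phenol coupling.

Step 2
Reactants: 3 5-(4-bromo-2,6-dimethoxyphenoxy)-1,2,3-trimethoxybenzene
Product: 4 6-(4-bromo-2,6-dimethoxyphenoxy)-2,3,4-trimethoxybenzaldehyde
Conditions: POCl3, DMF, 0 to 70 °C; then H2O
Reagents that add atoms: N,N-dimethylformamide CN(C)C=O; water O
Why: Vilsmeier–Haack formylation. The free positions of the trimethoxyphenoxy ring are activated by an ortho aryloxy, an ortho methoxy and a para methoxy group, whereas those of the bromo ring have only two oxygen activators and a deactivating bromine. The two reactive positions are equivalent, so one aldehyde is expected.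

Step 3
Reactants: 4 6-(4-bromo-2,6-dimethoxyphenoxy)-2,3,4-trimethoxybenzaldehyde
Product: 6 6-(4-bromo-2,6-dimethoxyphenoxy)-2,3,4-trimethoxyphenol, via aryl formate 5 (not isolated)
Conditions: mCPBA, CH2Cl2, 0 °C to rt; aq. NaHCO3 wash; then K2CO3 (cat.), MeOH, rt
Reagents that add atoms: 3-chloroperoxybenzoic acid OOC(=O)c1cccc(Cl)c1
Why: Baeyer–Villiger (Dakin-type) oxidation; an aryl group with ortho and para oxygens migrates in preference to hydride. Methanolysis of the formate frees the phenol.

Step 4
Reactants: 3 5-(4-bromo-2,6-dimethoxyphenoxy)-1,2,3-trimethoxybenzene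
Product: 9 [3,5-dimethoxy-4-(3,4,5-trimethoxyphenoxy)phenyl]boronic acid, via aryllithium 7 (not isolated), via lithium triisopropoxyborate 8 (not isolated)
Conditions: n-BuLi, THF, −78 °C; B(OiPr)3, −78 °C to rt; aq. HCl
Reagents that add atoms: triisopropyl borate CC(C)OB(OC(C)C)OC(C)C; water O
Why: Bromine–lithium exchange at −78 °C is faster than ortho-lithiation of the methoxyarenes. Trapping with a trialkyl borate and acid hydrolysis is the standard route to arylboronic acids.

Step 5
Reactants: 6 6-(4-bromo-2,6-dimethoxyphenoxy)-2,3,4-trimethoxyphenol; 9 [3,5-dimethoxy-4-(3,4,5-trimethoxyphenoxy)phenyl]boronic acid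
Product: 10 rings D–G tetramer bromide 5-{4-[6-(4-bromo-2,6-dimethoxyphenoxy)-2,3,4-trimethoxyphenoxy]-2,6-dimethoxyphenoxy}-1,2,3-trimethoxybenzene
Conditions: Cu(OAc)2 (2 equiv), pyridine, 4 Å MS, CH2Cl2, air, rt
Reagents that add atoms: none
Why: Chan–Lam–Evans O-arylation in the same sense as step 1: the phenol bears the two ortho substituents and the boronic acid has free ortho positions. The bromine of 6 survives and becomes the handle for the next cycle.

Step 6
Reactants: 10 rings D–G tetramer bromide
Product: 13 rings D–G tetramer boronic acid (B(OH)2 in place of the bromine of 10), via tetramer aryllithium 11 (not isolated), via tetramer lithium triisopropoxyborate 12 (not isolated)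
Conditions: n-BuLi, THF, −78 °C; B(OiPr)3, −78 °C to rt; aq. HCl
Reagents that add atoms: triisopropyl borate CC(C)OB(OC(C)C)OC(C)C; water O
Why: Same bromine–lithium exchange and borylation as step 4. The substrate contains only methyl and diaryl ethers, which tolerate the aryllithium at −78 °C.

Step 7
Reactants: 6 6-(4-bromo-2,6-dimethoxyphenoxy)-2,3,4-trimethoxyphenol; 13 rings D–G tetramer boronic acid
Product: 14 rings B–G hexamer bromide (permethylated; bromine at B1)
Conditions: Cu(OAc)2 (2 equiv), pyridine, 4 Å MS, CH2Cl2, air, rt
Reagents that add atoms: none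
Why: Third Chan–Lam–Evans O-arylation of the same type, forming C6–O–D1. The boron-bearing carbon D1 has two free ortho positions, and the bromine at B1 is untouched.

Step 8
Reactants: 14 rings B–G hexamer bromide
Product: 15 rings B–G hexamer phenol (permethylated; free hydroxyl at B1)
Conditions: Pd2(dba)3, tBuXPhos, KOH, 1,4-dioxane/H2O, 100 °C; then aq. HCl
Reagents that add atoms: potassium hydroxide [K+].[OH-]
Why: Palladium-catalysed hydroxylation of an aryl bromide with hydroxide and a bulky biaryl di-tert-butylphosphine. The bromide is unhindered, and methyl and diaryl ethers are inert to aqueous KOH.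

Step 9
Reactants: 15 rings B–G hexamer phenol; 16 diethyl bromomalonate
Product: 17 diethyl 2-aryloxymalonate (aryl = permethylated rings B–G hexamer bonded at B1)
Conditions: K2CO3, acetone, reflux
Reagents that add atoms: none
Why: Williamson-type O-alkylation of an unhindered phenoxide by SN2 displacement at the activated α-carbon of the bromomalonate. This makes the future A1–O bond at an sp3 carbon.

Step 10
Reactants: 17 diethyl 2-aryloxymalonate; 18 diethyl 3-oxopentanedioate
Product: 20 diethyl 2,4,6-trihydroxy-5-aryloxybenzene-1,3-dicarboxylate (same aryl), via acyclic triketo triester 19 (not isolated)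
Conditions: NaOEt (3 equiv), EtOH/toluene, reflux; then 130 °C with EtOH distilled off; aq. HCl
Reagents that add atoms: none
Why: Proposed new method: the closest known reaction type is the alkoxide-mediated Claisen–Dieckmann condensation of diethyl malonate with 3-oxoglutarate esters (and the self-condensation of malonate) to phloroglucinol carboxylates; a malonate with an aryloxy group on its central carbon has not been used in it. The more acidic keto diester 18 is deprotonated first, and its enolate carbon attacks one ester carbonyl of 17 (bond A2–A3) to give the acyclic triketo triester 19 as a stabilised enolate. The second methylene of the oxoglutarate unit then attacks the remaining malonate ester in a 6-exo-trig Dieckmann-type acyl substitution (bond A5–A6), closing ring A as a cyclohexane-1,3,5-trione. Enolisation to the aromatic triol, held as a polyanion under ethoxide, pulls both reversible acylations forward. The step needs C-acylation to win over O-acylation; a pyranone formed by O-attack is reopened by ethoxide whereas the benzenoid product is not, so the carbocycle is the thermodynamic sink. The aryloxy group sits on a carbon whose two neighbours are carbonyl carbons, so there is no β-elimination path for loss of aryloxide. No stereocentre is formed. The main kinetic handicap, enolisation of 17 at its own C–H, is met by forcing conditions with removal of ethanol, as in the parent reaction.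

Step 11
Reactants: 20 diethyl 2,4,6-trihydroxy-5-aryloxybenzene-1,3-dicarboxylate
Product: 22 2-aryloxybenzene-1,3,5-triol (same aryl), via dicarboxylic acid 21 (not isolated)
Conditions: NaOH, H2O/EtOH/THF, reflux, N2; then HCl to pH 1, 80 °C
Reagents that add atoms: none
Why: Saponification followed by decarboxylation. 2,4,6-Trihydroxybenzoic acids lose CO2 readily through their β-keto acid tautomers once acidified and warmed. Nitrogen protects the phloroglucinolate from air oxidation.

Step 12
Reactants: 22 2-aryloxybenzene-1,3,5-triol
Product: 23 target heptamer CNP0292517.0 (all eighteen hydroxyls free)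
Conditions: BBr3 (excess), CH2Cl2, −78 °C to rt; then MeOH/H2O, 0 °C
Reagents that add atoms: none
Why: Lewis-acid ether cleavage; bromide attacks the methyl carbon of each boron-complexed aryl methyl ether. The six diaryl ethers have no sp3 carbon and should persist. The work-up is kept acidic and oxygen-free to protect the polyphenol.

## Compound list

1 | 4-bromo-2,6-dimethoxyphenol | COc1cc(Br)cc(OC)c1O | starting material
2 | (3,4,5-trimethoxyphenyl)boronic acid | COc1cc(B(O)O)cc(OC)c1OC | starting material
3 | 5-(4-bromo-2,6-dimethoxyphenoxy)-1,2,3-trimethoxybenzene | COc1cc(Br)cc(OC)c1Oc1cc(OC)c(OC)c(OC)c1 | intermediate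
4 | 6-(4-bromo-2,6-dimethoxyphenoxy)-2,3,4-trimethoxybenzaldehyde | COc1cc(Br)cc(OC)c1Oc1cc(OC)c(OC)c(OC)c1C=O | intermediate
5 | 6-(4-bromo-2,6-dimethoxyphenoxy)-2,3,4-trimethoxyphenyl formate | COc1cc(Br)cc(OC)c1Oc1cc(OC)c(OC)c(OC)c1OC=O | intermediate (not isolated)
6 | 6-(4-bromo-2,6-dimethoxyphenoxy)-2,3,4-trimethoxyphenol | COc1cc(Br)cc(OC)c1Oc1cc(OC)c(OC)c(OC)c1O | intermediate
7 | [3,5-dimethoxy-4-(3,4,5-trimethoxyphenoxy)phenyl]lithium | [Li]c1cc(OC)c(Oc2cc(OC)c(OC)c(OC)c2)c(OC)c1 | intermediate (not isolated)
8 | lithium [3,5-dimethoxy-4-(3,4,5-trimethoxyphenoxy)phenyl]tri(propan-2-yloxy)borate | [Li+].CC(C)O[B-](OC(C)C)(OC(C)C)c1cc(OC)c(Oc2cc(OC)c(OC)c(OC)c2)c(OC)c1 | intermediate (not isolated)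
9 | [3,5-dimethoxy-4-(3,4,5-trimethoxyphenoxy)phenyl]boronic acid | OB(O)c1cc(OC)c(Oc2cc(OC)c(OC)c(OC)c2)c(OC)c1 | intermediate
10 | rings D–G tetramer bromide, 5-{4-[6-(4-bromo-2,6-dimethoxyphenoxy)-2,3,4-trimethoxyphenoxy]-2,6-dimethoxyphenoxy}-1,2,3-trimethoxybenzene | COc1cc(Br)cc(OC)c1Oc1cc(OC)c(OC)c(OC)c1Oc1cc(OC)c(Oc2cc(OC)c(OC)c(OC)c2)c(OC)c1 | intermediate
11 | rings D–G tetramer aryllithium (lithium in place of the bromine of 10) | [Li]c1cc(OC)c(Oc2cc(OC)c(OC)c(OC)c2Oc2cc(OC)c(Oc3cc(OC)c(OC)c(OC)c3)c(OC)c2)c(OC)c1 | intermediate (not isolated)
12 | rings D–G tetramer lithium tri(propan-2-yloxy)borate | [Li+].CC(C)O[B-](OC(C)C)(OC(C)C)c1cc(OC)c(Oc2cc(OC)c(OC)c(OC)c2Oc2cc(OC)c(Oc3cc(OC)c(OC)c(OC)c3)c(OC)c2)c(OC)c1 | intermediate (not isolated)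
13 | rings D–G tetramer boronic acid (B(OH)2 in place of the bromine of 10) | OB(O)c1cc(OC)c(Oc2cc(OC)c(OC)c(OC)c2Oc2cc(OC)c(Oc3cc(OC)c(OC)c(OC)c3)c(OC)c2)c(OC)c1 | intermediate
14 | rings B–G hexamer bromide, 5-{4-[6-(4-{6-(4-bromo-2,6-dimethoxyphenoxy)-2,3,4-trimethoxyphenoxy}-2,6-dimethoxyphenoxy)-2,3,4-trimethoxyphenoxy]-2,6-dimethoxyphenoxy}-1,2,3-trimethoxybenzene | COc1cc(Br)cc(OC)c1Oc1cc(OC)c(OC)c(OC)c1Oc1cc(OC)c(Oc2cc(OC)c(OC)c(OC)c2Oc2cc(OC)c(Oc3cc(OC)c(OC)c(OC)c3)c(OC)c2)c(OC)c1 | intermediate
15 | rings B–G hexamer phenol (hydroxyl in place of the bromine of 14) | COc1cc(O)cc(OC)c1Oc1cc(OC)c(OC)c(OC)c1Oc1cc(OC)c(Oc2cc(OC)c(OC)c(OC)c2Oc2cc(OC)c(Oc3cc(OC)c(OC)c(OC)c3)c(OC)c2)c(OC)c1 | intermediate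
16 | diethyl bromomalonate | CCOC(=O)C(Br)C(=O)OCC | starting material
17 | diethyl 2-aryloxymalonate, aryl being the permethylated rings B–G hexamer bonded at B1 | CCOC(=O)C(C(=O)OCC)Oc1cc(OC)c(Oc2cc(OC)c(OC)c(OC)c2Oc2cc(OC)c(Oc3cc(OC)c(OC)c(OC)c3Oc3cc(OC)c(Oc4cc(OC)c(OC)c(OC)c4)c(OC)c3)c(OC)c2)c(OC)c1 | intermediate
18 | diethyl 3-oxopentanedioate | CCOC(=O)CC(=O)CC(=O)OCC | starting material
19 | diethyl 2-aryloxy-4-(ethoxycarbonyl)-3,5-dioxoheptanedioate (same aryl) | CCOC(=O)CC(=O)C(C(=O)OCC)C(=O)C(C(=O)OCC)Oc1cc(OC)c(Oc2cc(OC)c(OC)c(OC)c2Oc2cc(OC)c(Oc3cc(OC)c(OC)c(OC)c3Oc3cc(OC)c(Oc4cc(OC)c(OC)c(OC)c4)c(OC)c3)c(OC)c2)c(OC)c1 | intermediate (not isolated)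
20 | diethyl 2,4,6-trihydroxy-5-aryloxybenzene-1,3-dicarboxylate (same aryl) | CCOC(=O)c1c(O)c(C(=O)OCC)c(O)c(Oc2cc(OC)c(Oc3cc(OC)c(OC)c(OC)c3Oc3cc(OC)c(Oc4cc(OC)c(OC)c(OC)c4Oc4cc(OC)c(Oc5cc(OC)c(OC)c(OC)c5)c(OC)c4)c(OC)c3)c(OC)c2)c1O | intermediate
21 | 2,4,6-trihydroxy-5-aryloxybenzene-1,3-dicarboxylic acid (same aryl) | OC(=O)c1c(O)c(C(=O)O)c(O)c(Oc2cc(OC)c(Oc3cc(OC)c(OC)c(OC)c3Oc3cc(OC)c(Oc4cc(OC)c(OC)c(OC)c4Oc4cc(OC)c(Oc5cc(OC)c(OC)c(OC)c5)c(OC)c4)c(OC)c3)c(OC)c2)c1O | intermediate (not isolated)
22 | 2-aryloxybenzene-1,3,5-triol (same aryl; ring A free, rings B–G permethylated) | Oc1cc(O)c(Oc2cc(OC)c(Oc3cc(OC)c(OC)c(OC)c3Oc3cc(OC)c(Oc4cc(OC)c(OC)c(OC)c4Oc4cc(OC)c(Oc5cc(OC)c(OC)c(OC)c5)c(OC)c4)c(OC)c3)c(OC)c2)c(O)c1 | intermediate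
23 | CNP0292517.0, the heptamer with eighteen free hydroxyls | Oc1cc(O)c(Oc2cc(O)c(Oc3cc(O)c(O)c(O)c3Oc3cc(O)c(Oc4cc(O)c(O)c(O)c4Oc4cc(O)c(Oc5cc(O)c(O)c(O)c5)c(O)c4)c(O)c3)c(O)c2)c(O)c1 | target

## Step count and least certain steps

Total: 12 steps. Longest linear sequence: 11 steps (1, 2, 3, 5, 6, 7, 8, 9, 10, 11, 12); step 4 is the side branch.

**Step 10 (key step, proposed new method).**
- Risk: the malonate 17 is held as its unreactive enolate, so acylation stalls. Meanwhile the keto diester 18 condenses with itself, or ethoxide removes an ethoxycarbonyl group from 17 by retro-Claisen cleavage. Incomplete second acylation would leave the acyclic stage or a pyranone.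
- Fallback, by known chemistry: the route leaves at hexamer bromide 14. An Ullmann-type coupling (CuI, picolinic acid, K3PO4, DMSO, 90 °C) with purchasable 2,4,6-trimethoxyphenol (COc1cc(OC)c(O)c(OC)c1) joins a phenol with two ortho substituents to an aryl bromide with none. It should give the fully methylated heptamer F1. BBr3 then cleaves all eighteen methyl ethers, and the route is rejoined at target 23.
- Cost of the fallback: it gives up the ring-forming idea and exposes the most electron-rich phenol to copper at 90 °C. It is nonetheless shorter than the main sequence from 14.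

**Step 7 (and, at smaller scale, step 5).**
- Risk: slow transmetalation and C–O bond formation at a crowded copper centre, which lets protodeboronation and oxidative hydroxylation of the large boronic acid 13 consume it.
- Fallback: from phenol 6, palladium-catalysed hydroxylation (Pd2(dba)3, tBuXPhos, KOH) gives 4-(2-hydroxy-3,4,5-trimethoxyphenoxy)-3,5-dimethoxyphenol F2. Benzyl bromide with K2CO3 at room temperature should alkylate the unhindered, more acidic B1 hydroxyl and give 6-[4-(benzyloxy)-2,6-dimethoxyphenoxy]-2,3,4-trimethoxyphenol F3. F3 carries no bromine, so it can be joined to tetramer bromide 10 by Ullmann-type coupling (CuI, picolinic acid, K3PO4, DMSO, 90 °C) to give the hexamer benzyl ether F4. Hydrogenolysis (H2, Pd/C) returns to the route at hexamer phenol 15.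

**Step 8.**
- Risk: the phenoxide product competes with hydroxide for the arylpalladium intermediate and forms a symmetrical diaryl ether; reduction of the bromide to the arene is a second side path.
- Fallback: from 14, Miyaura borylation (Pd(dppf)Cl2, bis(pinacolato)diboron, KOAc, dioxane, 90 °C) gives the hexamer pinacol boronate F5. Oxidation with H2O2/NaOH then gives 15. This replaces C–O bond formation at palladium by C–B bond formation and a boron-to-oxygen shift.

**Step 9.**
- Risk: halophilic attack of the electron-rich phenoxide on bromine of 16, which brominates the ring and reduces the reagent, and a second alkylation of the acidic product.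
- Fallback: from 15, Rh2(OAc)4-catalysed O–H insertion of diethyl diazomalonate (CCOC(=O)C(=[N+]=[N-])C(=O)OCC) in benzene or CH2Cl2 gives 17 directly under neutral conditions. No new compound arises (entry F0 below).

**Step 12.**
- Risk: incomplete cleavage of fifteen ethers, and degradation of the unprotected, highly nucleophilic phloroglucinol ring A under BBr3 and HBr (ring protonation or bromination), followed by oxidation on work-up.
- Fallback: the order of the last two operations is reversed. From diester 20, BBr3 demethylation is carried out while ring A is still deactivated by its two ester groups, giving the diethyl 2,4,6-trihydroxy-5-aryloxybenzene-1,3-dicarboxylate with all rings B–G hydroxyls free F6. Hydrolysis and decarboxylation in hot, degassed dilute HCl then lead to target 23 without any alkaline stage.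

## Further compounds

F1 | step 10 | fully methylated heptamer (2,4,6-trimethoxyphenyl ether of 15) | COc1cc(OC)c(Oc2cc(OC)c(Oc3cc(OC)c(OC)c(OC)c3Oc3cc(OC)c(Oc4cc(OC)c(OC)c(OC)c4Oc4cc(OC)c(Oc5cc(OC)c(OC)c(OC)c5)c(OC)c4)c(OC)c3)c(OC)c2)c(OC)c1
F2 | step 7 | 4-(2-hydroxy-3,4,5-trimethoxyphenoxy)-3,5-dimethoxyphenol | COc1cc(O)cc(OC)c1Oc1cc(OC)c(OC)c(OC)c1O
F3 | step 7 | 6-[4-(benzyloxy)-2,6-dimethoxyphenoxy]-2,3,4-trimethoxyphenol | COc1cc(OCc2ccccc2)cc(OC)c1Oc1cc(OC)c(OC)c(OC)c1O
F4 | step 7 | rings B–G hexamer benzyl ether (benzyl ether of 15 at B1) | COc1cc(OCc2ccccc2)cc(OC)c1Oc1cc(OC)c(OC)c(OC)c1Oc1cc(OC)c(Oc2cc(OC)c(OC)c(OC)c2Oc2cc(OC)c(Oc3cc(OC)c(OC)c(OC)c3)c(OC)c2)c(OC)c1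
F5 | step 8 | rings B–G hexamer pinacol boronate (4,4,5,5-tetramethyl-1,3,2-dioxaborolan-2-yl in place of the bromine of 14) | CC1(C)OB(OC1(C)C)c1cc(OC)c(Oc2cc(OC)c(OC)c(OC)c2Oc2cc(OC)c(Oc3cc(OC)c(OC)c(OC)c3Oc3cc(OC)c(Oc4cc(OC)c(OC)c(OC)c4)c(OC)c3)c(OC)c2)c(OC)c1
F0 | step 9 | none | none
F6 | step 12 | diethyl 2,4,6-trihydroxy-5-aryloxybenzene-1,3-dicarboxylate with all hydroxyls of rings B–G free | CCOC(=O)c1c(O)c(C(=O)OCC)c(O)c(Oc2cc(O)c(Oc3cc(O)c(O)c(O)c3Oc3cc(O)c(Oc4cc(O)c(O)c(O)c4Oc4cc(O)c(Oc5cc(O)c(O)c(O)c5)c(O)c4)c(O)c3)c(O)c2)c1O
A1 | alternative 1 | rings A–B dimer, 2-{[3,5-dimethoxy-4-(triisopropylsilyloxy)phenyl]oxy}-1,3,5-trimethoxybenzene | COc1cc(OC)c(Oc2cc(OC)c(O[Si](C(C)C)(C(C)C)C(C)C)c(OC)c2)c(OC)c1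
A2 | alternative 1 | 3,5-dimethoxy-4H-pyran-4-one | COC1=COC=C(OC)C1=O
A3 | alternative 1 | triphenyl[(2,4,6-trimethoxyphenoxy)methyl]phosphonium chloride | COc1cc(OC)c(OC[P+](c2ccccc2)(c2ccccc2)c2ccccc2)c(OC)c1.[Cl-]
A4 | alternative 2 | rings A–C trimer with C3 hydroxyl free and C6 oxygen as triethylsilyl ether | COc1cc(OC)c(Oc2cc(OC)c(Oc3cc(O)c(OC)c(OC)c3O[Si](CC)(CC)CC)c(OC)c2)c(OC)c1
A5 | alternative 2 | 4-{1-[2,6-dimethoxy-4-(2,4,6-trimethoxyphenoxy)phenoxy]ethenyl}-2,3-dimethoxy-4-(triethylsilyloxy)cyclobut-2-en-1-one | COC1=C(OC)C(O[Si](CC)(CC)CC)(C(=C)Oc2c(OC)cc(Oc3c(OC)cc(OC)cc3OC)cc2OC)C1=O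
A6 | alternative 2 | dimethyl squarate (3,4-dimethoxycyclobut-3-ene-1,2-dione) | COC1=C(OC)C(=O)C1=O
A7 | alternative 3 | heptamer with D5 hydroxyl free, D3 as ethyl ether and all other hydroxyls as methyl ethers | COc1cc(OC)c(Oc2cc(OC)c(Oc3cc(OC)c(OC)c(OC)c3Oc3cc(OCC)c(Oc4cc(OC)c(OC)c(OC)c4Oc4cc(OC)c(Oc5cc(OC)c(OC)c(OC)c5)c(OC)c4)c(O)c3)c(OC)c2)c(OC)c1
A8 | alternative 3 | ethynyl ether of the permethylated rings A–C phenol (ethynyloxy at C6) | C#COc1c(OC)c(OC)c(OC)cc1Oc1c(OC)cc(Oc2c(OC)cc(OC)cc2OC)cc1OC
A9 | alternative 3 | 3-ethoxy-4-aryloxycyclobut-2-en-1-one, aryl being the permethylated rings E–G trimer bonded at E1 | CCOC1=CC(=O)C1Oc1cc(OC)c(OC)c(OC)c1Oc1cc(OC)c(Oc2cc(OC)c(OC)c(OC)c2)c(OC)c1
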